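**Plan**
- Cuts: ring C is opened at two bonds at once, C4–C3 and O1–C2. This gives 2-hydroxy-3,4-dimethoxybenzaldehyde (ring A with O1, C8a, C4a, C4) and the aryl methyl ynol ether MeO–C3≡C2–Ar (ring B, 3-OMe already in place). The ynol ether is then cut at C2–C1′ into an aryl bromide and a methoxyacetylide.
- Enabling feature: C2=C3 of the pyran-4-one is a fully substituted enol ether (OMe on C3, aryl and O1 on C2), so it is an ynol ether at the alkyne oxidation level. O1–C8a–C4a–C4(=O) is a salicylaldehyde less two hydrogens. The O-methyl group has no β-hydrogen, so this ynol ether cannot collapse to a ketene on heating.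
- Key idea: formyl C4 and the O-bearing alkyne carbon C3 are both electrophilic. They are joined by polarity reversal through an acyl–Rh species in an electro-oxidative [4+2] annulation, with the anode as oxidant and H2 as the only by-product.
- Forward order: rings A and B are bought, and the 3′-OH is set apart from the four OMe groups as a benzyl ether. C2–C1′ is made by Negishi alkynylation, ring C closes last, and hydrogenolysis ends the route.
- Stereochemistry: none to set.

Key step: step 3

Remark: diplotrin B has no stereocentre, no stereogenic axis and no configurable double bond, so the request for a single enantiomer is met trivially and no step needs stereocontrol. Compounds 1, 3 and 7 are taken as catalogue chemicals.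

Step 1
Reactants: 1 5-bromo-2-methoxyphenol
Product: 2 2-(benzyloxy)-4-bromo-1-methoxybenzene
Conditions: BnBr (1.1 equiv), K2CO3 (1.5 equiv), DMF, rt to 50 °C
Reagents that add atoms: benzyl bromide, BrCc1ccccc1
Why: Williamson ether synthesis on the only acidic O–H masks the future 3′-OH with a group that tolerates strong base, Pd(0), Rh(III) and the anode.

Step 2
Reactants: 2 2-(benzyloxy)-4-bromo-1-methoxybenzene; 3 2-chloro-1,1-dimethoxyethane (chloroacetaldehyde dimethyl acetal)
Product: 6 2-(benzyloxy)-1-methoxy-4-(methoxyethynyl)benzene, via lithium methoxyacetylide 4 (not isolated), via methoxyethynylzinc chloride 5 (not isolated)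
Conditions: Et2NH, n-BuLi, THF, 0 °C (LiNEt2, 3.0 equiv per 3); 3 (1.5 equiv), 0 °C; ZnCl2 in THF, 0 °C to rt; then 2, XPhos Pd G3 (2 mol %), 40 °C; aq. NaHCO3 work-up, filtration through basic alumina
Reagents that add atoms: none
Why: double elimination (MeOH, HCl) and deprotonation of the chloroacetal is the standard entry to lithium alkoxyacetylides, and Negishi alkynylation of aryl halides with alkoxyethynylzinc halides is a known C(sp2)–C(sp) coupling whose basic medium spares the acid-labile ynol ether.

Step 3
Reactants: 6 2-(benzyloxy)-1-methoxy-4-(methoxyethynyl)benzene; 7 2-hydroxy-3,4-dimethoxybenzaldehyde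
Product: 8 2-[3-(benzyloxy)-4-methoxyphenyl]-3,7,8-trimethoxy-4H-chromen-4-one
Conditions: [Cp*RhCl2]2 (2.5 mol %), KOPiv (1 equiv), n-Bu4NPF6 (0.1 M), dry DMF, 80 °C, N2, undivided cell, graphite-felt anode, Pt cathode, constant current 4 mA (2.2–2.5 F/mol); 6 (1.5 equiv) added in portions
Reagents that add atoms: none
Why: Proposed new method: the phenoxide of 7 binds Cp*Rh(III), pivalate-assisted cleavage of the formyl C–H bond gives a five-membered acyl-rhodacycle that chelation protects from decarbonylation, 6 inserts into the Rh–acyl bond to give a seven-membered oxarhodacycle, C–O reductive elimination (possibly oxidation-induced) releases 8, and the anode returns the metal to Rh(III) while the cathode turns the two released protons into H2. The closest known reaction type is the Rh(III)-catalysed oxidative annulation of salicylaldehydes with diaryl and alkyl aryl alkynes to 2,3-disubstituted chromones, known with Cu(II) and with anodic turnover, and the O-substituted alkyne is the new element. The one ring formed, pyran-4-one ring C, closes as a formal [4+2] annulation (O1–C8a–C4a–C4 from 7 plus C3≡C2 from 6), with C4–C3 made by syn migratory insertion and O1–C2 by reductive elimination from the seven-membered metallacycle, and no stereocentre arises. The step needs one regiochemical outcome, acyl carbon to the OMe-bearing carbon, and both biases of 6 point that way: oxygen donation makes the O-bearing carbon the electrophilic terminus that accepts the migrating acyl group and the aryl-bearing carbon the nucleophilic terminus that takes the cationic metal, and aryl alkyl alkynes are known to place the aryl-bearing carbon on Rh and hence next to O1. Two carbons that are both electrophilic in ordinary chemistry (formyl C4 and ynol-ether C3) are thus joined through the polarity-reversed acyl–Rh species, and syn insertion leaves OMe trans to Rh, which disfavours β-methoxide elimination. Anodic turnover is chosen because 6 adds carboxylic acids and is activated by Cu(II) or Ag(I) salts, whereas here the medium stays pivalate-buffered, no acid builds up, and the methyl ynol ether has no β-hydrogen for retro-ene loss at 80 °C.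

Step 4
Reactants: 8 2-[3-(benzyloxy)-4-methoxyphenyl]-3,7,8-trimethoxy-4H-chromen-4-one
Product: 9 diplotrin B, 2-(3-hydroxy-4-methoxyphenyl)-3,7,8-trimethoxy-4H-chromen-4-one
Conditions: H2 (1 atm), 10 % Pd/C, EtOAc/MeOH, rt
Reagents that add atoms: none
Why: catalytic hydrogenolysis cleaves only the benzylic C–O bond, since the tetrasubstituted vinylogous-ester C2=C3 bond, the C4 carbonyl and the four methyl ethers are inert under these conditions.

**Compound list**
1 | 5-bromo-2-methoxyphenol | COc1ccc(Br)cc1O | starting material
2 | 2-(benzyloxy)-4-bromo-1-methoxybenzene | COc1ccc(Br)cc1OCc1ccccc1 | intermediate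
3 | 2-chloro-1,1-dimethoxyethane | COC(CCl)OC | starting material
4 | lithium methoxyacetylide | [Li]C#COC | intermediate
5 | methoxyethynylzinc chloride | Cl[Zn]C#COC | intermediate
6 | 2-(benzyloxy)-1-methoxy-4-(methoxyethynyl)benzene | COC#Cc1ccc(OC)c(OCc2ccccc2)c1 | intermediate
7 | 2-hydroxy-3,4-dimethoxybenzaldehyde | COc1ccc(C=O)c(O)c1OC | starting material
8 | 2-[3-(benzyloxy)-4-methoxyphenyl]-3,7,8-trimethoxy-4H-chromen-4-one | COc1ccc(-c2oc3c(OC)c(OC)ccc3c(=O)c2OC)cc1OCc1ccccc1 | intermediate
9 | diplotrin B | COc1ccc(-c2oc3c(OC)c(OC)ccc3c(=O)c2OC)cc1O | target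

Total step count: 4
Longest linear sequence: 4 steps (1 → 2 → 6 → 8 → 9)

**Steps most likely to fail**

**Step 3 (labelled step).**
- The alkyne may insert with the reverse orientation, or the phenoxide may attack the O-bearing carbon first. Either gives isoflavone-type connectivity.
- The ynol ether may be lost before insertion, by addition of pivalic acid, phenol or adventitious water, or by direct oxidation at the anode.
- The electron-rich phenoxide may be oxidised in competition with the catalyst.
- Methoxide may be eliminated after insertion.

Fallback, known chemistry only, from 7 back to 8. The C3 oxygen is installed after ring closure.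
- The sulfoxonium ylide 1-[3-(benzyloxy)-4-methoxyphenyl]-2-[dimethyl(oxo)-λ6-sulfanylidene]ethan-1-one F1 is made from commercial methyl 3-(benzyloxy)-4-methoxybenzoate and dimethylsulfoxonium methylide (Me3S(O)I, KOt-Bu, THF, reflux).
- A redox-neutral Rh(III)-catalysed formyl C–H acylmethylation and cyclodehydration of 7 with F1 ([Cp*RhCl2]2, AgSbF6, PivOH, DCE, 100 °C) should give the flavone 2-[3-(benzyloxy)-4-methoxyphenyl]-7,8-dimethoxy-4H-chromen-4-one F2.
- C3-lithiation (LDA, THF, −78 °C), borylation with B(OMe)3 and oxidation in the same flask (H2O2, AcOH) should give the flavonol 2-[3-(benzyloxy)-4-methoxyphenyl]-3-hydroxy-7,8-dimethoxy-4H-chromen-4-one F3.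
- Methylation of F3 (MeI, K2CO3, acetone) returns to 8.

**Step 2.**
- The threefold elimination and metalation of the chloroacetal may be incomplete.
- Oxidative addition into the electron-rich C–Br bond may be sluggish in the presence of amine and alkoxide.
- The ynol ether may hydrate during isolation.

Fallback from 2 back to 6. The triple bond is made by elimination rather than by cross-coupling.
- Br/Li exchange on 2 (n-BuLi, THF, −78 °C) and acylation with N,2-dimethoxy-N-methylacetamide should give 1-[3-(benzyloxy)-4-methoxyphenyl]-2-methoxyethan-1-one F4.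
- Chelation-controlled enolisation and triflation (KHMDS, PhNTf2, THF, −78 °C) should give (Z)-1-[3-(benzyloxy)-4-methoxyphenyl]-2-methoxyvinyl triflate F5, in which H and OTf are anti.
- Elimination with KOt-Bu (THF, −78 °C to rt) gives 6.

**Step 4.**
- The pyranone C2=C3 bond may be partly saturated on prolonged exposure.
- Hydrogenolysis may stall through catalyst poisoning by residues carried over from the electrolysis.

Fallback from 1 back to 9. The reductive unmasking is avoided altogether by carrying the 3′-oxygen as a fluoride-labile silyl ether.
- Silylation of 1 (TIPSCl, imidazole, DMF) gives (5-bromo-2-methoxyphenoxy)triisopropylsilane F6.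
- Negishi alkynylation with 5 as in step 2 gives triisopropyl[2-methoxy-5-(methoxyethynyl)phenoxy]silane F7.
- Annulation with 7 as in step 3 gives 3,7,8-trimethoxy-2-[4-methoxy-3-(triisopropylsilyloxy)phenyl]-4H-chromen-4-one F8.
- TBAF (THF, 0 °C) releases 9.

**Further compounds**
F1 | step 3 | 1-[3-(benzyloxy)-4-methoxyphenyl]-2-[dimethyl(oxo)-λ6-sulfanylidene]ethan-1-one | COc1ccc(C(=O)C=S(C)(C)=O)cc1OCc1ccccc1
F2 | step 3 | 2-[3-(benzyloxy)-4-methoxyphenyl]-7,8-dimethoxy-4H-chromen-4-one | COc1ccc(-c2cc(=O)c3ccc(OC)c(OC)c3o2)cc1OCc1ccccc1
F3 | step 3 | 2-[3-(benzyloxy)-4-methoxyphenyl]-3-hydroxy-7,8-dimethoxy-4H-chromen-4-one | COc1ccc(-c2oc3c(OC)c(OC)ccc3c(=O)c2O)cc1OCc1ccccc1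
F4 | step 2 | 1-[3-(benzyloxy)-4-methoxyphenyl]-2-methoxyethan-1-one | COCC(=O)c1ccc(OC)c(OCc2ccccc2)c1
F5 | step 2 | (Z)-1-[3-(benzyloxy)-4-methoxyphenyl]-2-methoxyvinyl trifluoromethanesulfonate | CO/C=C(\OS(=O)(=O)C(F)(F)F)c1ccc(OC)c(OCc2ccccc2)c1
F6 | step 4 | (5-bromo-2-methoxyphenoxy)triisopropylsilane | COc1ccc(Br)cc1O[Si](C(C)C)(C(C)C)C(C)C
F7 | step 4 | triisopropyl[2-methoxy-5-(methoxyethynyl)phenoxy]silane | COC#Cc1ccc(OC)c(O[Si](C(C)C)(C(C)C)C(C)C)c1
F8 | step 4 | 3,7,8-trimethoxy-2-[4-methoxy-3-(triisopropylsilyloxy)phenyl]-4H-chromen-4-one | COc1ccc(-c2oc3c(OC)c(OC)ccc3c(=O)c2OC)cc1O[Si](C(C)C)(C(C)C)C(C)C
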